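The runs are simulated for an exercise; noise was put on by code.

At late times the target readings of Saturday's and Monday's runs level off, and at different heights.

| flask | starting material | free catalyst | impurity | temperature | remark | time |
|---|---|---|---|---|---|---|
| Saturday's | 0.54 M | 0.56 mM | 0.40 mM | 75 °C | run made earlier |  |
| Monday's | 1.2 M | 0.56 mM | 0.40 mM | 110 °C | run made earlier |  |
| Thursday's | 0.80 M | 0.28 mM | 0.40 mM | 75 °C | run made earlier |  |
| green | 0.80 M | 0.56 mM | 0.40 mM | 140 °C |  | 10 min |
| violet | 0.80 M | 0.56 mM | 0.40 mM | 80 °C |  | 10 min |
| ochre | 0.80 M | 0.56 mM | 0.40 mM | 110 °C |  | 10 min |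

| run | time / min | target / % | starting material / % |
|---|---|---|---|
| Saturday's | 12.0 | 32.2 | 57.1 |
| Saturday's | 40.0 | 45.5 | 17.2 |
| Saturday's | 80.0 | 44.7 | 2.9 |
| Saturday's | 90.0 | 45.5 | 1.9 |
| Saturday's | 150 | 42.5 | 0 |
| Saturday's | 180 | 43.1 | 1.0 |
| Monday's | 3.00 | 23.7 | 33.5 |
| Monday's | 4.00 | 23.8 | 22.4 |
| Monday's | 8.00 | 27.9 | 8.4 |
| Monday's | 12.0 | 25.3 | 1.7 |
| Monday's | 20.0 | 30.4 | 0.3 |
| Monday's | 40.0 | 27.0 | 0.1 |
| Thursday's | 40.0 | 1.9 | 94.5 |
| Thursday's | 80.0 | 1.0 | 94.6 |
| Thursday's | 120 | 0 | 94.6 |
| Thursday's | 150 | 0.3 | 93.4 |
| Thursday's | 180 | 1.3 | 94.4 |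

(each reading ± 1 percentage point)

- what was read earlier has a scatter of 1 percentage point, one standard deviation
- in a conversion other conformer counts as not yet reacted

- the flask with the highest amount of target, in percent of the starting material charged ("all alike" if they lie within 1.5 percentage points) (green / violet / ochre / all alike)
- final target, as a percentage of the starting material charged, in green
- final target, as a percentage of the starting material charged, in violet
- final target, as a percentage of the starting material charged, in ochre

Saturday's run reads 43.7% of target from 90.0 min on, and Monday's reads 27.6% from 12.0 min on. Starting material stands at 1.9% and 1.7% at those times. A molecule of starting material therefore comes to a fork: it ends as target or as something unread. The late split, the unread part over the target, reads 1.29 at 75 °C and 2.63 at 110 °C. The two runs also differ in charge, so treating the split as a matter of temperature is an assumption. With a constant factor per degree, the late share, meaning the target standing once starting material is used up, is 41.2% for violet and 17.1% for green. Ochre shares Monday's temperature, so the same assumption gives it 27.6%.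

The second way goes by rate. Thursday's run, with 0.28 mM of free catalyst under 0.40 mM of impurity, barely moves. The three flasks hold the catalyst and impurity of Saturday's and Monday's runs, so the pseudo-first-order constants read from those runs are taken over: 0.0440 min⁻¹ at 75 °C and 0.310 min⁻¹ at 110 °C. The same factor per degree gives 0.0582 min⁻¹ for violet, hence 44.1% converted in 10 min. Saturday's first reading puts 75.1% of the converted part in target. That makes 33.1% of target for violet and 71.7% for ochre.

The two ways part. In violet the late share cheats: the reckoned half-life of starting material, 11.9 min, is longer than the 10 min allowed, so violet is expected to stop short of its late state. In ochre the rate way cheats: Monday's first reading already shows a share of 35.6%, lower than Saturday's. My own reckoning is therefore 17.1% for green, 33.1% for violet and 27.6% for ochre, with violet highest.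

The forecast differs, naming ochre, with 21% for green, 29% for violet and 31% for ochre: “Ochre is narrowly ahead.”

At 10 min the flasks hold 17.8% of target in green, 33.1% in violet and 26.6% in ochre, so violet holds the most target.

    starting material + free catalyst → free catalyst + target (k = 360 L mol⁻¹ min⁻¹, Ea = 65.0 kJ mol⁻¹)
    free catalyst + other conformer → free catalyst + isomer of the product A (k = 870 L mol⁻¹ min⁻¹, Ea = 42.0 kJ mol⁻¹)
    free catalyst + impurity → spent catalyst (k = 25000 L mol⁻¹ min⁻¹, Ea = 41.0 kJ mol⁻¹)
    2 starting material → self-condensation product (k = 1.70 × 10⁻⁴ L mol⁻¹ min⁻¹, Ea = 89.0 kJ mol⁻¹)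
    target ⇌ isomer of the product B (K = 1.30, k = 0.0570 min⁻¹, Ea = 114 kJ mol⁻¹, ΔH = 23.0 kJ mol⁻¹)
    starting material ⇌ other conformer (K = 0.0300, k = 0.180 min⁻¹, Ea = 106 kJ mol⁻¹, ΔH = 31.0 kJ mol⁻¹)
    (constants at 80 °C)

At 10.0 min violet still makes target 2.08 times faster than it uses it up, each step taken net, and its 33.1% stands below the late share of 41.2%. Green, with starting material at 0%, holds 17.8% against its late share of 17.1%, and violet, left until 100 min, reaches 40.6%.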